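**Strategy.** Ring B of the pterocarpan core is closed by an intramolecular Friedel–Crafts acylation that joins C11b of ring A to C11a (pterocarpan numbering). The step exploits that C11b is para to the chromene oxygen and ortho to O5, hence the most nucleophilic carbon of ring A and the only one that reaches the acyl carbon through a six-membered transition state. Bringing C11a in as a ketone makes C6a epimerisable, so a single transfer hydrogenation with dynamic kinetic resolution then sets C6a and C11a, and acid closes ring C. The precursor is an open-chain 2-aryl-3-aryloxypropanoic acid whose two aryl groups both come from 2,2-dimethyl-2H-chromen-5-ol.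

Key step: step 10

Remark: the sense of induction of the two chiral catalysts (steps 5 and 11) is assigned by analogy with 2,2-dimethylchromenes and 3-arylchroman-4-ones; the enantiomeric catalyst would be used if the opposite sense were found.

**Step 1**
Reactants: 1 cyclohexane-1,3-dione; 2 3-methylbut-2-enal
Product: 3 2,2-dimethyl-2,6,7,8-tetrahydro-5H-chromen-5-one
Conditions: ethylenediammonium diacetate (10 mol%), MeOH, rt
Reagents that add atoms: none
Why: Knoevenagel condensation of the dione with the enal gives a 1-oxatriene that closes by oxa-6π-electrocyclisation (formal [3+3] annulation), which places the gem-dimethylpyran ring on the future aromatic ring.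

**Step 2**
Reactants: 3 2,2-dimethyl-2,6,7,8-tetrahydro-5H-chromen-5-one
Product: 5 2,2-dimethyl-2H-chromen-5-ol, via α-phenylselanyl ketone 4 (not isolated)
Conditions: LiN(i-Pr)2, THF, −78 °C; PhSeCl, −78 °C; then H2O2 (30% aq.), pyridine, CH2Cl2, 0 °C to rt
Reagents that add atoms: none
Why: Kinetic deprotonation of the vinylogous ester at C6 and selenenylation, then oxidation to the selenoxide and syn-elimination, should give a cross-conjugated dienone that tautomerises to the phenol (selenoxide elimination with aromatisation).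

**Step 3**
Reactants: 5 2,2-dimethyl-2H-chromen-5-ol; 6 2-chloro-N-methoxy-N-methylacetamide
Product: 7 2-[(2,2-dimethyl-2H-chromen-5-yl)oxy]-N-methoxy-N-methylacetamide
Conditions: K2CO3, KI (cat.), DMF, 60 °C
Reagents that add atoms: none
Why: Williamson ether synthesis (SN2) of the phenoxide on the α-chloro amide brings in C6 and C6a as a Weinreb amide, the acyl form that accepts a single addition of an aryllithium.

**Step 4**
Reactants: 5 2,2-dimethyl-2H-chromen-5-ol
Product: 8 5-(methoxymethoxy)-2,2-dimethyl-2H-chromene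
Conditions: NaH, DMF, 0 °C; MOMCl, 0 °C to rt
Reagents that add atoms: chloromethyl methyl ether (MOMCl), COCCl
Why: O-Alkylation of the sodium phenoxide masks the oxygen that becomes O11 and supplies the directing group for the ortho-lithiation of step 7.

**Step 5**
Reactants: 8 5-(methoxymethoxy)-2,2-dimethyl-2H-chromene
Product: 9 (3R,4R)-3,4-epoxy-5-(methoxymethoxy)-2,2-dimethylchromane
Conditions: [(R,R)-N,N'-bis(3,5-di-tert-butylsalicylidene)cyclohexane-1,2-diaminato]MnCl (4 mol%), 4-phenylpyridine N-oxide (20 mol%), aq. NaOCl (pH 11.3), CH2Cl2, 0 °C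
Reagents that add atoms: sodium hypochlorite, [Na+].[O-]Cl
Why: Jacobsen–Katsuki epoxidation of a cis-disubstituted aryl-conjugated alkene, for which 2,2-dimethylchromenes are the standard substrates; the (R,R)-salen ligand is expected to direct oxygen transfer to the face that gives the (3R,4R)-epoxide, which fixes the carbinol centre of the target.

**Step 6**
Reactants: 9 (3R,4R)-3,4-epoxy-5-(methoxymethoxy)-2,2-dimethylchromane
Product: 10 (3R)-5-(methoxymethoxy)-2,2-dimethylchroman-3-ol
Conditions: LiAlH4, THF, 0 °C to rt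
Reagents that add atoms: none
Why: Hydride should open the epoxide by SN2 attack at the benzylic C4 and not at the neopentyl C3, so the C3–O bond is untouched and the R configuration of the carbinol is kept.

**Step 7**
Reactants: 10 (3R)-5-(methoxymethoxy)-2,2-dimethylchroman-3-ol; 7 2-[(2,2-dimethyl-2H-chromen-5-yl)oxy]-N-methoxy-N-methylacetamide
Product: 11 2-[(2,2-dimethyl-2H-chromen-5-yl)oxy]-1-[(3R)-3-hydroxy-5-(methoxymethoxy)-2,2-dimethylchroman-6-yl]ethan-1-one
Conditions: n-BuLi (2.3 equiv), TMEDA, THF, −20 to 0 °C; then 7, −78 to 0 °C; aq. NH4Cl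
Reagents that add atoms: none
Why: After deprotonation of the alcohol the MOM ether directs lithiation to C6, its only free ortho position, and the aryllithium adds once to the Weinreb amide because the chelated tetrahedral adduct survives until work-up (directed ortho-metalation and Weinreb ketone synthesis); no stereocentre is touched.

**Step 8**
Reactants: 11 2-[(2,2-dimethyl-2H-chromen-5-yl)oxy]-1-[(3R)-3-hydroxy-5-(methoxymethoxy)-2,2-dimethylchroman-6-yl]ethan-1-one; 12 (methoxymethyl)triphenylphosphonium chloride
Product: 13 (3R)-6-{1-[(2,2-dimethyl-2H-chromen-5-yl)oxy]-3-methoxyprop-2-en-2-yl}-5-(methoxymethoxy)-2,2-dimethylchroman-3-ol (E/Z mixture)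
Conditions: 12 (3.5 equiv), KOt-Bu (3.3 equiv), THF, 0 °C; then 11, 0 °C to rt
Reagents that add atoms: none
Why: Wittig olefination with methoxymethylenetriphenylphosphorane turns the ketone carbon (C6a) into an enol ether that carries C11a at the aldehyde oxidation level; the excess of ylide allows for the free alkoxide and the alkene geometry is irrelevant.

**Step 9**
Reactants: 13 (3R)-6-{1-[(2,2-dimethyl-2H-chromen-5-yl)oxy]-3-methoxyprop-2-en-2-yl}-5-(methoxymethoxy)-2,2-dimethylchroman-3-ol (E/Z mixture)
Product: 15 3-[(2,2-dimethyl-2H-chromen-5-yl)oxy]-2-[(3R)-3-hydroxy-5-(methoxymethoxy)-2,2-dimethylchroman-6-yl]propanoic acid (both C2 epimers), via aldehyde 14 (not isolated)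
Conditions: 1 M HCl, THF, 0 °C to rt; then NaClO2, NaH2PO4, 2-methyl-2-butene, t-BuOH/H2O, 0 °C
Reagents that add atoms: water, O; sodium chlorite, [Na+].[O-]Cl=O
Why: Acid hydrolysis of the enol ether frees the α-aryl aldehyde, which is oxidised without isolation by chlorite (Pinnick oxidation) with 2-methyl-2-butene as hypochlorite scavenger to protect the chromene; C6a forms without control here, which does not matter because it is equilibrated in step 11.

**Step 10**
Reactants: 15 3-[(2,2-dimethyl-2H-chromen-5-yl)oxy]-2-[(3R)-3-hydroxy-5-(methoxymethoxy)-2,2-dimethylchroman-6-yl]propanoic acid (both C2 epimers)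
Product: 18 3-[(3R)-3-hydroxy-5-(methoxymethoxy)-2,2-dimethylchroman-6-yl]-8,8-dimethyl-2,3-dihydro-4H,8H-pyrano[2,3-f]chromen-4-one (both C3 epimers), via mixed anhydride 16 (not isolated), via ketone trifluoroacetate 17 (not isolated)
Conditions: (CF3CO)2O (3.5 equiv), CH2Cl2, 0 °C to rt; evaporation; then NaHCO3 (cat.), MeOH, 0 °C
Reagents that add atoms: none
Why: Trifluoroacetic anhydride turns the acid into its mixed anhydride (and the carbinol into a trifluoroacetate that methanol removes afterwards); C11b of ring A attacks the activated acyl carbon C11a, and loss of trifluoroacetate and of the ring proton gives the aryl ketone. The closest known reaction is the Friedel–Crafts cyclisation of 3-aryloxypropanoic acids to chroman-4-ones. Ring B closes in the 6-exo-trig mode at the acyl carbon. No stereocentre is formed; C6a stays a mixture and becomes the enolisable α-carbon of the new ketone, which is what the resolution in step 11 requires. The step needs regioselectivity for C11b and chemoselectivity against the chromene alkene and the MOM ether: C11b is the only free position ortho to O5, it is activated para by the pyran oxygen and is the only carbon that gives a six-membered ring, and anhydride activation without a metal halide or mineral acid should leave the acid-sensitive groups intact.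

**Step 11**
Reactants: 18 3-[(3R)-3-hydroxy-5-(methoxymethoxy)-2,2-dimethylchroman-6-yl]-8,8-dimethyl-2,3-dihydro-4H,8H-pyrano[2,3-f]chromen-4-one (both C3 epimers)
Product: 20 CNP0126417.1 (the 6aR,11aR-pterocarpan target), via cis-isoflavan-4-ol 19 (not isolated)
Conditions: RuCl[(R,R)-TsDPEN](p-cymene) (2 mol%), HCO2H/Et3N (5:2 azeotrope), EtOAc, 40 °C; then HCl (cat.), MeOH, rt
Reagents that add atoms: none
Why: Noyori–Ikariya transfer hydrogenation with dynamic kinetic resolution: triethylamine equilibrates C6a through the enol while the (R,R)-catalyst should reduce only the (6aR)-ketone, from the face that gives the cis-(3R,4R)-alcohol (C6a and C11a of the target), and acid then ionises the benzylic C11a–OH so that the MOM-bearing oxygen closes ring C on the cation with loss of the methoxymethyl group, the cis ring fusion being the only unstrained one so that C11a follows C6a.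

**Compound list**

1 | cyclohexane-1,3-dione | O=C1CCCC(=O)C1 | starting material
2 | 3-methylbut-2-enal | CC(C)=CC=O | starting material
3 | 2,2-dimethyl-2,6,7,8-tetrahydro-5H-chromen-5-one | CC1(C)C=CC2=C(O1)CCCC2=O | intermediate
4 | 2,2-dimethyl-6-(phenylselanyl)-2,6,7,8-tetrahydro-5H-chromen-5-one (α-phenylselanyl ketone) | CC1(C)C=CC2=C(O1)CCC([Se]c3ccccc3)C2=O | intermediate
5 | 2,2-dimethyl-2H-chromen-5-ol | CC1(C)C=Cc2c(O)cccc2O1 | intermediate
6 | 2-chloro-N-methoxy-N-methylacetamide | CON(C)C(=O)CCl | starting material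
7 | 2-[(2,2-dimethyl-2H-chromen-5-yl)oxy]-N-methoxy-N-methylacetamide | CON(C)C(=O)COc1cccc2OC(C)(C)C=Cc12 | intermediate
8 | 5-(methoxymethoxy)-2,2-dimethyl-2H-chromene | COCOc1cccc2OC(C)(C)C=Cc12 | intermediate
9 | (3R,4R)-3,4-epoxy-5-(methoxymethoxy)-2,2-dimethylchromane | COCOc1cccc2OC(C)(C)[C@@H]3O[C@@H]3c12 | intermediate
10 | (3R)-5-(methoxymethoxy)-2,2-dimethylchroman-3-ol | COCOc1cccc2OC(C)(C)[C@H](O)Cc12 | intermediate
11 | 2-[(2,2-dimethyl-2H-chromen-5-yl)oxy]-1-[(3R)-3-hydroxy-5-(methoxymethoxy)-2,2-dimethylchroman-6-yl]ethan-1-one | COCOc1c(C(=O)COc3cccc4OC(C)(C)C=Cc34)ccc2OC(C)(C)[C@H](O)Cc12 | intermediate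
12 | (methoxymethyl)triphenylphosphonium chloride | COC[P+](c1ccccc1)(c1ccccc1)c1ccccc1.[Cl-] | starting material
13 | (3R)-6-{1-[(2,2-dimethyl-2H-chromen-5-yl)oxy]-3-methoxyprop-2-en-2-yl}-5-(methoxymethoxy)-2,2-dimethylchroman-3-ol (E/Z mixture) | COCOc1c(C(=COC)COc3cccc4OC(C)(C)C=Cc34)ccc2OC(C)(C)[C@H](O)Cc12 | intermediate
14 | 3-[(2,2-dimethyl-2H-chromen-5-yl)oxy]-2-[(3R)-3-hydroxy-5-(methoxymethoxy)-2,2-dimethylchroman-6-yl]propanal (both C2 epimers) | COCOc1c(C(C=O)COc3cccc4OC(C)(C)C=Cc34)ccc2OC(C)(C)[C@H](O)Cc12 | intermediate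
15 | 3-[(2,2-dimethyl-2H-chromen-5-yl)oxy]-2-[(3R)-3-hydroxy-5-(methoxymethoxy)-2,2-dimethylchroman-6-yl]propanoic acid (both C2 epimers) | COCOc1c(C(C(=O)O)COc3cccc4OC(C)(C)C=Cc34)ccc2OC(C)(C)[C@H](O)Cc12 | intermediate
16 | mixed trifluoroacetic anhydride of 15 with the carbinol as its trifluoroacetate | COCOc1c(C(C(=O)OC(=O)C(F)(F)F)COc3cccc4OC(C)(C)C=Cc34)ccc2OC(C)(C)[C@H](OC(=O)C(F)(F)F)Cc12 | intermediate
17 | O-trifluoroacetate of ketone 18 | O=C1c2ccc3OC(C)(C)C=Cc3c2OCC1c1ccc2OC(C)(C)[C@H](OC(=O)C(F)(F)F)Cc2c1OCOC | intermediate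
18 | 3-[(3R)-3-hydroxy-5-(methoxymethoxy)-2,2-dimethylchroman-6-yl]-8,8-dimethyl-2,3-dihydro-4H,8H-pyrano[2,3-f]chromen-4-one (both C3 epimers) | O=C1c2ccc3OC(C)(C)C=Cc3c2OCC1c1ccc2OC(C)(C)[C@H](O)Cc2c1OCOC | intermediate
19 | (3R,4R)-3-[(3R)-3-hydroxy-5-(methoxymethoxy)-2,2-dimethylchroman-6-yl]-8,8-dimethyl-3,4-dihydro-2H,8H-pyrano[2,3-f]chromen-4-ol (cis) | O[C@H]1c2ccc3OC(C)(C)C=Cc3c2OC[C@H]1c1ccc2OC(C)(C)[C@H](O)Cc2c1OCOC | intermediate
20 | CNP0126417.1: (6aR,11aR)-pterocarpan with a 2,2-dimethyl-2H-pyran ring fused to ring A (O on C3, CH= on C4) and an (R)-3-hydroxy-2,2-dimethyl-3,4-dihydro-2H-pyran ring fused to ring D (O on C9, CH2 on C10) | CC1(C)C=Cc2c(ccc3c2OC[C@H]2c4ccc5c(c4O[C@@H]32)C[C@@H](O)C(C)(C)O5)O1 | target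

**Step count and risks**

Total step count: 11. Longest linear sequence: 10 steps (steps 1, 2, 4, 5, 6, 7, 8, 9, 10, 11); step 3 is the side branch.

Steps most likely to fail:

1. Step 10 (key step). The mixed anhydride may cyclise too slowly without a stronger acid, and a stronger acid would protonate the chromene alkene or cleave the MOM ether. The ortho MOM oxygen may also attack the activated acyl group, or aryloxide may be lost by β-elimination. Fallback (sets out from 13, returns at 18): the same ring closure is run at the aldehyde oxidation level. Hydrolysis of 13 (1 M HCl, THF) gives aldehyde 14. Me2AlCl (CH2Cl2, −78 °C) should promote Friedel–Crafts hydroxyalkylation of ring A by the aldehyde to give the 4-hydroxyisoflavan F1 as a mixture of stereoisomers. MnO2 (CH2Cl2, rt) should oxidise the benzylic alcohol, and not the hindered non-benzylic carbinol, to ketone 18.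

2. Step 11. Epimerisation of C6a may be slower than reduction, the catalyst may be mismatched with the existing carbinol centre, or the benzylic alcohol may dehydrate to the isoflav-3-ene before ring C closes, which would erase C6a. Fallback (sets out from 18, returns at 20): reagent-controlled reduction and separation replace the catalytic resolution. LiBH(s-Bu)3 (THF, −78 °C) should give the cis-alcohol 19 together with its (3S,4S)-diastereomer F2. HCl (cat.) in MeOH should convert these into 20 and its (6aS,11aS)-diastereomer F3. Because the carbinol centre is fixed, the two are diastereomers and would be separated by preparative HPLC or crystallisation.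

3. Step 7. Lithiation may occur at C8 or at the benzylic C4 instead of C6, or the aryllithium may enolise the Weinreb amide instead of adding to it. Fallback (sets out from 2 and commercial 1-(2,4-dihydroxyphenyl)ethan-1-one, returns at 11): the regiochemistry is fixed by a chromenylation instead of a lithiation.
   - Condensation of the acetophenone with 2 (pyridine, 140 °C) should give 1-(5-hydroxy-2,2-dimethyl-2H-chromen-6-yl)ethan-1-one F4, because the chelated hydroxyl stays passive and the pyran closes between the two oxygens.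
   - MOM protection (NaH, MOMCl) gives the MOM ether F5.
   - Epoxidation with the same MnCl(salen) catalyst and conditions as in step 5 gives the (3R,4R)-epoxy ketone F6.
   - Hydrogenolysis of the benzylic C–O bond (H2, Pd/C, EtOAc) gives the hydroxy ketone F7.
   - Bromination of the lithium enolate (LiN(SiMe3)2, THF, −78 °C; NBS) gives the bromo ketone F8.
   - Williamson etherification of F8 with 5 (K2CO3, acetone) gives 11.

**Further compounds**

F1 | step 10 | 3-[(3R)-3-hydroxy-5-(methoxymethoxy)-2,2-dimethylchroman-6-yl]-8,8-dimethyl-3,4-dihydro-2H,8H-pyrano[2,3-f]chromen-4-ol (mixture of C3/C4 stereoisomers) | OC1c2ccc3OC(C)(C)C=Cc3c2OCC1c1ccc2OC(C)(C)[C@H](O)Cc2c1OCOC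
F2 | step 11 | (3S,4S)-3-[(3R)-3-hydroxy-5-(methoxymethoxy)-2,2-dimethylchroman-6-yl]-8,8-dimethyl-3,4-dihydro-2H,8H-pyrano[2,3-f]chromen-4-ol (cis) | O[C@@H]1c2ccc3OC(C)(C)C=Cc3c2OC[C@@H]1c1ccc2OC(C)(C)[C@H](O)Cc2c1OCOC
F3 | step 11 | (6aS,11aS)-diastereomer of 20 with the same (R)-carbinol | CC1(C)C=Cc2c(ccc3c2OC[C@@H]2c4ccc5c(c4O[C@H]32)C[C@@H](O)C(C)(C)O5)O1
F4 | step 7 | 1-(5-hydroxy-2,2-dimethyl-2H-chromen-6-yl)ethan-1-one | CC(=O)c1ccc2OC(C)(C)C=Cc2c1O
F5 | step 7 | 1-[5-(methoxymethoxy)-2,2-dimethyl-2H-chromen-6-yl]ethan-1-one | CC(=O)c1ccc2OC(C)(C)C=Cc2c1OCOC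
F6 | step 7 | 1-[(3R,4R)-3,4-epoxy-5-(methoxymethoxy)-2,2-dimethylchroman-6-yl]ethan-1-one | CC(=O)c1ccc2OC(C)(C)[C@@H]3O[C@@H]3c2c1OCOC
F7 | step 7 | 1-[(3R)-3-hydroxy-5-(methoxymethoxy)-2,2-dimethylchroman-6-yl]ethan-1-one | CC(=O)c1ccc2OC(C)(C)[C@H](O)Cc2c1OCOC
F8 | step 7 | 2-bromo-1-[(3R)-3-hydroxy-5-(methoxymethoxy)-2,2-dimethylchroman-6-yl]ethan-1-one | BrCC(=O)c1ccc2OC(C)(C)[C@H](O)Cc2c1OCOC
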